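**Retrosynthetic overview**

- Feature: ring A is a hexasubstituted benzene whose C5 oxygen, C6 prenyl, C7 oxygen and C8 carbon follow the hydroxyl / alkyl / silyloxy / C–H pattern that a vinylketene–ynol ether benzannulation delivers, with C4a and C8a already part of a 4-pyranone.
- Endgame disconnections: C5–OMe (methylation), then the chromene ring (O7–CMe2 and C8–CH=, propargyl ether Claisen cascade), back to the 5-hydroxy-6-prenyl-7-silyloxy flavone 26.
- Key disconnection: ring A at C8a–C8, C7–C8, C5–C6 and C4a–C5, giving the oxepine-fused 2-diazoacetyl-4-pyranone 16 and the prenyl-substituted silyloxyalkyne 21 (Kowalski homologation of a 4-methylpent-3-enoate).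
- 16 comes from pyranone-2-carboxylate 13; the oxepine is closed by copper-catalysed intramolecular O-vinylation (aryl O–C(=CMe2) bond) of bromoalkene 12; the pyranone comes from oxalylation and cyclodehydration of the C-alkylated aryl 1,3-diketone 8, made from 3,4-dimethoxyphenol.
- Order of ring formation: ring B (bought) → pyranone (ring C) → oxepine → ring A → chromene ring.

Key step: step 13

Remark on the chemistry: compounds 11–16 and 22–24 are numbered as 4-pyranones (O1; C2 with the carbonyl-derived side chain; C3–H; C4=O; C5 with the side-chain CH2; C6 with ring B). From 25 on flavone numbering is used, so pyranone C2 and C3 become C8a and C4a. "Oxepinoflavone" means the 4',5'-dimethoxyflavone whose C3 and C2' are bridged by CH2–C(=CMe2)–O. The target has no stereocentre and no configured double bond. The 7-silyl ether is a vinylogous silyl ester, so it is removed before any basic alkylation and the chelated 5-hydroxyl is methylated last.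

**Route**

Step 1
Reactants: 1 3,4-dimethoxyphenol
Product: 2 1-(2-hydroxy-4,5-dimethoxyphenyl)ethan-1-one
Conditions: AcOH, BF3·OEt2, 90 °C
Reagents that add atoms: acetic acid, CC(=O)O
Why: BF3-mediated Friedel–Crafts (Fries-type) acylation of the electron-rich phenol should take the acetyl group to C6, ortho to the hydroxyl and para to the 3-methoxy group.

Step 2
Reactants: 2 1-(2-hydroxy-4,5-dimethoxyphenyl)ethan-1-one
Product: 3 1-[2-(benzyloxy)-4,5-dimethoxyphenyl]ethan-1-one
Conditions: BnBr, K2CO3, DMF, 60 °C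
Reagents that add atoms: benzyl bromide, BrCc1ccccc1
Why: Williamson etherification masks the phenol so that the later tricarbonyl chain cannot close to a chromone instead of the pyranone.

Step 3
Reactants: 3 1-[2-(benzyloxy)-4,5-dimethoxyphenyl]ethan-1-one
Product: 4 1-[2-(benzyloxy)-4,5-dimethoxyphenyl]butane-1,3-dione
Conditions: NaH, EtOAc, THF, reflux; aq. HCl work-up
Reagents that add atoms: ethyl acetate, CCOC(C)=O
Why: Crossed Claisen condensation of the methyl ketone enolate with ethyl acetate is driven by formation of the stabilised diketonate.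

Step 4
Reactants: 5 3-methylbuta-1,2-diene
Product: 7 1,2-dibromo-3-methylbut-2-ene, via 2,3-dibromo-3-methylbut-1-ene 6 (not isolated)
Conditions: Br2, CH2Cl2, −78 °C to rt; then 40 °C
Reagents that add atoms: bromine, BrBr
Why: Electrophilic addition of bromine to the allene places bromine on the central carbon through the 2-bromoallyl cation, and the tertiary allylic dibromide formed first should equilibrate by allylic transposition to the primary bromide with the tetrasubstituted alkene.

Step 5
Reactants: 4 1-[2-(benzyloxy)-4,5-dimethoxyphenyl]butane-1,3-dione; 7 1,2-dibromo-3-methylbut-2-ene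
Product: 8 1-[2-(benzyloxy)-4,5-dimethoxyphenyl]-2-(2-bromo-3-methylbut-2-en-1-yl)butane-1,3-dione (racemic, configurationally labile)
Conditions: K2CO3, acetone, reflux
Reagents that add atoms: none
Why: SN2 C-alkylation of the soft diketonate by the primary 2-bromoallylic bromide should proceed with the vinylic bromide left untouched.

Step 6
Reactants: 8 1-[2-(benzyloxy)-4,5-dimethoxyphenyl]-2-(2-bromo-3-methylbut-2-en-1-yl)butane-1,3-dione; 9 diethyl oxalate
Product: 11 ethyl 6-[2-(benzyloxy)-4,5-dimethoxyphenyl]-5-(2-bromo-3-methylbut-2-en-1-yl)-4-oxo-4H-pyran-2-carboxylate, via triketo ester 10 (not isolated)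
Conditions: LiN(iPr)2 (2.3 equiv), THF, −78 to 0 °C; (CO2Et)2, −78 °C; aq. HCl work-up; then TsOH·H2O (cat.), toluene, 80 °C
Reagents that add atoms: none
Why: Claisen-type γ-acylation of the 1,3-diketone dianion with diethyl oxalate gives the 2,4,6-triketo ester, whose acid-catalysed cyclodehydration is the standard route to 4-pyranone-2-carboxylates, and the benzyl ether leaves the pyranone as the only possible mode of closure.

Step 7
Reactants: 11 ethyl 6-[2-(benzyloxy)-4,5-dimethoxyphenyl]-5-(2-bromo-3-methylbut-2-en-1-yl)-4-oxo-4H-pyran-2-carboxylate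
Product: 12 ethyl 5-(2-bromo-3-methylbut-2-en-1-yl)-6-(2-hydroxy-4,5-dimethoxyphenyl)-4-oxo-4H-pyran-2-carboxylate
Conditions: BCl3, C6HMe5, CH2Cl2, −78 °C; MeOH then H2O
Reagents that add atoms: none
Why: Lewis-acid debenzylation with pentamethylbenzene as cation scavenger should cleave the benzyl ether at low temperature while the methyl ethers, the ester and the alkenyl bromide (which rules out hydrogenolysis) persist.

Step 8
Reactants: 12 ethyl 5-(2-bromo-3-methylbut-2-en-1-yl)-6-(2-hydroxy-4,5-dimethoxyphenyl)-4-oxo-4H-pyran-2-carboxylate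
Product: 13 ethyl 9,10-dimethoxy-4-oxo-6-(propan-2-ylidene)-5,6-dihydro-4H-pyrano[3,2-d][1]benzoxepine-2-carboxylate (the 4-pyranone-2-carboxylate whose C5–CH2–C(=CMe2)–O–aryl bridge forms the oxepine)
Conditions: copper iodide CuI (10 mol %), 1,10-phenanthroline (20 mol %), Cs2CO3, dioxane, 90 °C
Reagents that add atoms: none
Why: Ullmann-type copper-catalysed intramolecular O-vinylation of the phenoxide with the alkenyl bromide should close the seven-membered ring and fix the double bond in the exocyclic isopropylidene position, because the bromine-bearing carbon is the one that becomes oxygen-bound and the pyranone offers no competing enolisable site.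

Step 9
Reactants: 13 ethyl 9,10-dimethoxy-4-oxo-6-(propan-2-ylidene)-5,6-dihydro-4H-pyrano[3,2-d][1]benzoxepine-2-carboxylate
Product: 14 9,10-dimethoxy-4-oxo-6-(propan-2-ylidene)-5,6-dihydro-4H-pyrano[3,2-d][1]benzoxepine-2-carboxylic acid
Conditions: LiOH·H2O (1.1 equiv), THF/H2O, 0 °C; then cold 0.5 M HCl to pH 3
Reagents that add atoms: lithium hydroxide, [Li+].[OH-]
Why: Saponification of the activated heteroaryl ester under cold, near-stoichiometric conditions should spare the pyranone, and the tetrasubstituted aryl enol ether should tolerate base and the brief cold acidification.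

Step 10
Reactants: 14 9,10-dimethoxy-4-oxo-6-(propan-2-ylidene)-5,6-dihydro-4H-pyrano[3,2-d][1]benzoxepine-2-carboxylic acid
Product: 16 2-(diazoacetyl)-9,10-dimethoxy-6-(propan-2-ylidene)-5,6-dihydro-4H-pyrano[3,2-d][1]benzoxepin-4-one, via isobutyl carbonic anhydride 15 (not isolated)
Conditions: iBuOCOCl, N-methylmorpholine, THF, −15 °C; then CH2N2, Et2O, 0 °C
Reagents that add atoms: diazomethane, C=[N+]=[N-]
Why: Arndt–Eistert-type acylation of diazomethane by the mixed carbonic anhydride should give the diazomethyl ketone without liberating HCl, which protects the enol ether.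

Step 11
Reactants: 17 4-methylpent-3-enoic acid
Product: 18 ethyl 4-methylpent-3-enoate
Conditions: EtI, K2CO3, DMF, rt
Reagents that add atoms: iodoethane, CCI
Why: O-alkylation of the carboxylate under mild base avoids the acid-promoted lactonisation and double-bond migration of the β,γ-unsaturated acid.

Step 12
Reactants: 18 ethyl 4-methylpent-3-enoate
Product: 21 triisopropyl[(5-methylhex-4-en-1-yn-1-yl)oxy]silane, via lithium dibromoenolate 19 (not isolated), via lithium ynolate 20 (not isolated)
Conditions: CH2Br2, lithium 2,2,6,6-tetramethylpiperidide, THF, −78 °C; 18; n-BuLi, −78 to 0 °C; iPr3SiCl, −78 °C to rt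
Reagents that add atoms: dibromomethane, BrCBr; triisopropylsilyl chloride, CC(C)[Si](Cl)(C(C)C)C(C)C
Why: Kowalski ester homologation (addition of dibromomethyllithium, bromine–lithium exchange on the dibromoenolate and 1,2-shift) should give the lithium ynolate, which the bulky silyl chloride traps on oxygen.

Step 13
Reactants: 16 2-(diazoacetyl)-9,10-dimethoxy-6-(propan-2-ylidene)-5,6-dihydro-4H-pyrano[3,2-d][1]benzoxepin-4-one; 21 triisopropyl[(5-methylhex-4-en-1-yn-1-yl)oxy]silane
Product: 26 5-hydroxy-6-prenyl-7-(triisopropylsilyloxy) oxepinoflavone, via pyranonyl ketene 22 (not isolated), via cyclobutenone 23 (not isolated), via dienylketene 24 (not isolated), via cyclohexadienone 25 (not isolated)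
Conditions: 21 (1.5 equiv), hν (365 nm), ClCH2CH2Cl (degassed), 25 °C; then 80 °C
Reagents that add atoms: none
Why: Irradiation expels N2 from 16 and pyranone C2 migrates to the carbene carbon (Wolff rearrangement) to give ketene 22 with the C8a–C8 bond in place, after which the prenyl-bearing nucleophilic carbon of ynol ether 21 attacks the ketene carbonyl carbon and [2+2] cycloaddition gives cyclobutenone 23 (C5–C6 and C7–C8 formed). Four-electron conrotatory ring opening on warming gives dienylketene 24, whose thermal disrotatory six-electron electrocyclisation onto the pyranone C3–H carbon closes ring A through the C4a–C5 bond to give cyclohexadienone 25, and enolisation to the phenol chelated to the C4 carbonyl makes the sequence irreversible. The closest known reaction is the Danheiser benzannulation in its photochemical Wolff form, in which aryl, heteroaryl and alkenyl diazomethyl ketones combine with triisopropylsilyloxyalkynes to give resorcinol monosilyl ethers. No stereocentre remains, the sp3 carbons of 23 and 25 being transient and racemic. The step needs regiocontrol in the [2+2] event, which the polarisation of the ynol ether secures (prenyl ortho and silyloxy meta to the new hydroxyl), and site control in the electrocyclisation, which is fixed because the ketene-bearing pyranone carbon has only one carbon neighbour (the C–H carbon), the other being the ring oxygen; long-wavelength light is chosen to spare the aryl-pyranone and enol ether chromophores.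

Step 14
Reactants: 26 5-hydroxy-6-prenyl-7-(triisopropylsilyloxy) oxepinoflavone
Product: 27 5,7-dihydroxy-6-prenyl oxepinoflavone
Conditions: Bu4NF, AcOH, THF, 0 °C
Reagents that add atoms: none
Why: Buffered fluoride should cleave the aryl silyl ether, a vinylogous silyl ester of the C4 carbonyl, without touching the enol ether or the alkenes.

Step 15
Reactants: 27 5,7-dihydroxy-6-prenyl oxepinoflavone; 28 3-chloro-3-methylbut-1-yne
Product: 29 5-hydroxy-7-[(2-methylbut-3-yn-2-yl)oxy]-6-prenyl oxepinoflavone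
Conditions: DBU, CuCl2·2H2O (1 mol %), MeCN, 0 °C
Reagents that add atoms: none
Why: Copper-catalysed propargylic etherification should alkylate only the acidic 7-hydroxyl, the 5-hydroxyl being held in a hydrogen bond to the C4 carbonyl.

Step 16
Reactants: 29 5-hydroxy-7-[(2-methylbut-3-yn-2-yl)oxy]-6-prenyl oxepinoflavone
Product: 31 5-hydroxy-6-prenyl oxepinoflavone with a 2,2-dimethyl-2H-pyran ring fused at C7–O and C8, via 8-allenyl phenol 30 (not isolated)
Conditions: PhNEt2, 150 °C
Reagents that add atoms: none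
Why: Aromatic propargyl Claisen rearrangement to C8, the only free ortho position, followed by rearomatisation, 1,5-hydrogen shift and oxa-six-electron electrocyclisation, should close the 2,2-dimethylchromene ring.

Step 17
Reactants: 31 5-hydroxy-6-prenyl oxepinoflavone with a 2,2-dimethyl-2H-pyran ring fused at C7–O and C8
Product: 32 target CNP0192589.0 (5-methoxy-6-prenyl oxepinoflavone with the 2,2-dimethyl-2H-pyran ring fused at C7–O and C8)
Conditions: MeI, K2CO3, DMF, 40 °C
Reagents that add atoms: iodomethane, CI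
Why: Williamson methylation of the chelated 5-hydroxyl, the only remaining acidic site, should complete the target.

**Compound list**

1 | 3,4-dimethoxyphenol | COc1ccc(O)cc1OC | starting material
2 | 1-(2-hydroxy-4,5-dimethoxyphenyl)ethan-1-one | CC(=O)c1cc(OC)c(OC)cc1O | intermediate
3 | 1-[2-(benzyloxy)-4,5-dimethoxyphenyl]ethan-1-one | CC(=O)c1cc(OC)c(OC)cc1OCc1ccccc1 | intermediate
4 | 1-[2-(benzyloxy)-4,5-dimethoxyphenyl]butane-1,3-dione | CC(=O)CC(=O)c1cc(OC)c(OC)cc1OCc1ccccc1 | intermediate
5 | 3-methylbuta-1,2-diene | CC(C)=C=C | starting material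
6 | 2,3-dibromo-3-methylbut-1-ene | C=C(Br)C(C)(C)Br | intermediate
7 | 1,2-dibromo-3-methylbut-2-ene | CC(C)=C(Br)CBr | intermediate
8 | 1-[2-(benzyloxy)-4,5-dimethoxyphenyl]-2-(2-bromo-3-methylbut-2-en-1-yl)butane-1,3-dione (racemic) | CC(=O)C(CC(Br)=C(C)C)C(=O)c1cc(OC)c(OC)cc1OCc1ccccc1 | intermediate
9 | diethyl oxalate | CCOC(=O)C(=O)OCC | starting material
10 | triketo ester: ethyl 5-[2-(benzyloxy)-4,5-dimethoxybenzoyl]-7-bromo-8-methyl-2,4-dioxonon-7-enoate (racemic) | CCOC(=O)C(=O)CC(=O)C(CC(Br)=C(C)C)C(=O)c1cc(OC)c(OC)cc1OCc1ccccc1 | intermediate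
11 | ethyl 6-[2-(benzyloxy)-4,5-dimethoxyphenyl]-5-(2-bromo-3-methylbut-2-en-1-yl)-4-oxo-4H-pyran-2-carboxylate | CCOC(=O)c1cc(=O)c(CC(Br)=C(C)C)c(-c2cc(OC)c(OC)cc2OCc2ccccc2)o1 | intermediate
12 | ethyl 5-(2-bromo-3-methylbut-2-en-1-yl)-6-(2-hydroxy-4,5-dimethoxyphenyl)-4-oxo-4H-pyran-2-carboxylate | CCOC(=O)c1cc(=O)c(CC(Br)=C(C)C)c(-c2cc(OC)c(OC)cc2O)o1 | intermediate
13 | ethyl 9,10-dimethoxy-4-oxo-6-(propan-2-ylidene)-5,6-dihydro-4H-pyrano[3,2-d][1]benzoxepine-2-carboxylate | CCOC(=O)c1cc(=O)c2c(o1)-c1cc(OC)c(OC)cc1OC(=C(C)C)C2 | intermediate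
14 | 9,10-dimethoxy-4-oxo-6-(propan-2-ylidene)-5,6-dihydro-4H-pyrano[3,2-d][1]benzoxepine-2-carboxylic acid | OC(=O)c1cc(=O)c2c(o1)-c1cc(OC)c(OC)cc1OC(=C(C)C)C2 | intermediate
15 | isobutyl carbonic anhydride of acid 14 | CC(C)COC(=O)OC(=O)c1cc(=O)c2c(o1)-c1cc(OC)c(OC)cc1OC(=C(C)C)C2 | intermediate
16 | 2-(diazoacetyl)-9,10-dimethoxy-6-(propan-2-ylidene)-5,6-dihydro-4H-pyrano[3,2-d][1]benzoxepin-4-one | COc1cc2c(cc1OC)-c1oc(C(=O)C=[N+]=[N-])cc(=O)c1CC(=C(C)C)O2 | intermediate
17 | 4-methylpent-3-enoic acid | CC(C)=CCC(=O)O | starting material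
18 | ethyl 4-methylpent-3-enoate | CCOC(=O)CC=C(C)C | intermediate
19 | lithium dibromoenolate: lithium 1,1-dibromo-5-methylhexa-1,4-dien-2-olate | [Li+].[O-]C(=C(Br)Br)CC=C(C)C | intermediate
20 | lithium ynolate: lithium 5-methylhex-4-en-1-yn-1-olate | [Li+].[O-]C#CCC=C(C)C | intermediate
21 | triisopropyl[(5-methylhex-4-en-1-yn-1-yl)oxy]silane | CC(C)=CCC#CO[Si](C(C)C)(C(C)C)C(C)C | intermediate
22 | pyranonyl ketene: 9,10-dimethoxy-2-(2-oxoethenyl)-6-(propan-2-ylidene)-5,6-dihydro-4H-pyrano[3,2-d][1]benzoxepin-4-one | O=C=Cc1cc(=O)c2c(o1)-c1cc(OC)c(OC)cc1OC(=C(C)C)C2 | intermediate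
23 | cyclobutenone: 2-(3-methylbut-2-en-1-yl)-3-(triisopropylsilyloxy)cyclobut-2-en-1-one carrying the pyranobenzoxepinon-2-yl group at C4 (racemic) | O=C1C(CC=C(C)C)=C(O[Si](C(C)C)(C(C)C)C(C)C)C1c1cc(=O)c2c(o1)-c1cc(OC)c(OC)cc1OC(=C(C)C)C2 | intermediate
24 | dienylketene: (E)-2-prenyl-3-(triisopropylsilyloxy)-4-(pyranobenzoxepinon-2-yl)buta-1,3-dien-1-one, ketene carbon and pyranone cis | O=C=C(CC=C(C)C)/C(O[Si](C(C)C)(C(C)C)C(C)C)=C\c1cc(=O)c2c(o1)-c1cc(OC)c(OC)cc1OC(=C(C)C)C2 | intermediate
25 | cyclohexadienone: 4a-H keto tautomer of 26 (racemic) | O=C1C(CC=C(C)C)=C(O[Si](C(C)C)(C(C)C)C(C)C)C=C2OC3=C(C(=O)C12)CC(=C(C)C)Oc1cc(OC)c(OC)cc13 | intermediate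
26 | 5-hydroxy-6-prenyl-7-(triisopropylsilyloxy) oxepinoflavone | COc1cc2c(cc1OC)-c1oc3cc(O[Si](C(C)C)(C(C)C)C(C)C)c(CC=C(C)C)c(O)c3c(=O)c1CC(=C(C)C)O2 | intermediate
27 | 5,7-dihydroxy-6-prenyl oxepinoflavone | COc1cc2c(cc1OC)-c1oc3cc(O)c(CC=C(C)C)c(O)c3c(=O)c1CC(=C(C)C)O2 | intermediate
28 | 3-chloro-3-methylbut-1-yne | C#CC(C)(C)Cl | starting material
29 | 5-hydroxy-7-[(2-methylbut-3-yn-2-yl)oxy]-6-prenyl oxepinoflavone | COc1cc2c(cc1OC)-c1oc3cc(OC(C)(C)C#C)c(CC=C(C)C)c(O)c3c(=O)c1CC(=C(C)C)O2 | intermediate
30 | 8-allenyl phenol: 5,7-dihydroxy-8-(3-methylbuta-1,2-dien-1-yl)-6-prenyl oxepinoflavone | COc1cc2c(cc1OC)-c1oc3c(C=C=C(C)C)c(O)c(CC=C(C)C)c(O)c3c(=O)c1CC(=C(C)C)O2 | intermediate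
31 | 5-hydroxy-6-prenyl oxepinoflavone with 2,2-dimethyl-2H-pyran fused at C7–O and C8 | COc1cc2c(cc1OC)-c1oc3c4c(c(CC=C(C)C)c(O)c3c(=O)c1CC(=C(C)C)O2)OC(C)(C)C=C4 | intermediate
32 | CNP0192589.0: 5-methoxy-6-prenyl oxepinoflavone with 2,2-dimethyl-2H-pyran fused at C7–O and C8 | COc1cc2c(cc1OC)-c1oc3c4c(c(CC=C(C)C)c(OC)c3c(=O)c1CC(=C(C)C)O2)OC(C)(C)C=C4 | target

**Step count and risk**

Total step count: 17. Longest linear sequence: 14 steps (steps 1–3, 5–10 and 13–17).

The three steps most likely to fail:

Step 13 (key step). The excited aryl-pyranone chromophore may react on its own, or ketene 22 may dimerise or acylate the product phenol faster than it adds to 21. The fallback makes the same ketene without light. It sets out from 16 and comes back at 22, and so through 23 to 26. Diazoketone 16 is rearranged in the dark with silver benzoate AgO2CPh and Et3N in THF/H2O (Arndt–Eistert homologation) to 2-[9,10-dimethoxy-4-oxo-6-(propan-2-ylidene)-5,6-dihydro-4H-pyrano[3,2-d][1]benzoxepin-2-yl]acetic acid F1. This vinylogous β-keto acid is kept cold to avoid decarboxylation. 1-Chloro-N,N,2-trimethylprop-1-en-1-amine in CH2Cl2 at 0 °C should convert it, without free HCl, into the corresponding acetyl chloride F2. F2 is added slowly to 21 and Et3N in toluene at 25 °C; dehydrochlorination should give ketene 22, which 21 traps as cyclobutenone 23, and heating to 80 °C should carry 23 on to 26.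

Step 8. Oxidative addition of the copper phenoxide to the fully substituted alkenyl bromide may be slow, so that protodebromination or base-induced breakdown of the pyranone ester wins. The fallback reverses the polarity of the alkenyl partner and forms the C–O bond by oxidative coupling. It sets out from 11 and comes back at 13. Miyaura borylation of 11 (bis(pinacolato)diboron, PdCl2(dppf), KOAc, dioxane, 80 °C) should give ethyl 6-[2-(benzyloxy)-4,5-dimethoxyphenyl]-5-[3-methyl-2-(4,4,5,5-tetramethyl-1,3,2-dioxaborolan-2-yl)but-2-en-1-yl]-4-oxo-4H-pyran-2-carboxylate F3. Hydrogenolysis (H2, palladium on carbon, EtOAc), which the tetrasubstituted alkenyl boronate should survive, would give ethyl 6-(2-hydroxy-4,5-dimethoxyphenyl)-5-[3-methyl-2-(4,4,5,5-tetramethyl-1,3,2-dioxaborolan-2-yl)but-2-en-1-yl]-4-oxo-4H-pyran-2-carboxylate F4. Intramolecular Chan–Lam coupling (Cu(OAc)2, pyridine, 4 Å molecular sieves, O2, CH2Cl2, 25 °C) should then close the oxepine to 13.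

Step 12. Dibromomethyllithium or the amide base may deprotonate the acidic α-position of the β,γ-unsaturated ester instead of adding to the carbonyl, returning ester or its conjugated isomer. The fallback reaches the ynolate by oxidation of an acetylide. It sets out from 18 and comes back at 20. Reduction of 18 with iBu2AlH in CH2Cl2 at −78 °C should give 4-methylpent-3-enal F5. Corey–Fuchs olefination (CBr4, PPh3, CH2Cl2, 0 °C) gives 1,1-dibromo-5-methylhexa-1,4-diene F6. n-BuLi (2 equiv) in THF at −78 °C converts F6 into lithium 5-methylhex-4-en-1-yn-1-ide F7. Oxidation of F7 in the same flask with lithium tert-butyl peroxide (from tBuOOH and LiN(SiMe3)2, −78 to 0 °C) should give ynolate 20, which is silylated with iPr3SiCl to 21 as in the route.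

**Further compounds**

F1 | step 13 | 2-[9,10-dimethoxy-4-oxo-6-(propan-2-ylidene)-5,6-dihydro-4H-pyrano[3,2-d][1]benzoxepin-2-yl]acetic acid | OC(=O)Cc1cc(=O)c2c(o1)-c1cc(OC)c(OC)cc1OC(=C(C)C)C2
F2 | step 13 | 2-[9,10-dimethoxy-4-oxo-6-(propan-2-ylidene)-5,6-dihydro-4H-pyrano[3,2-d][1]benzoxepin-2-yl]acetyl chloride | ClC(=O)Cc1cc(=O)c2c(o1)-c1cc(OC)c(OC)cc1OC(=C(C)C)C2
F3 | step 8 | ethyl 6-[2-(benzyloxy)-4,5-dimethoxyphenyl]-5-[3-methyl-2-(4,4,5,5-tetramethyl-1,3,2-dioxaborolan-2-yl)but-2-en-1-yl]-4-oxo-4H-pyran-2-carboxylate | CCOC(=O)c1cc(=O)c(CC(B2OC(C)(C)C(C)(C)O2)=C(C)C)c(-c2cc(OC)c(OC)cc2OCc2ccccc2)o1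
F4 | step 8 | ethyl 6-(2-hydroxy-4,5-dimethoxyphenyl)-5-[3-methyl-2-(4,4,5,5-tetramethyl-1,3,2-dioxaborolan-2-yl)but-2-en-1-yl]-4-oxo-4H-pyran-2-carboxylate | CCOC(=O)c1cc(=O)c(CC(B2OC(C)(C)C(C)(C)O2)=C(C)C)c(-c2cc(OC)c(OC)cc2O)o1
F5 | step 12 | 4-methylpent-3-enal | CC(C)=CCC=O
F6 | step 12 | 1,1-dibromo-5-methylhexa-1,4-diene | CC(C)=CCC=C(Br)Br
F7 | step 12 | lithium 5-methylhex-4-en-1-yn-1-ide | [Li+].[C-]#CCC=C(C)C
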